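The route rests on cutting ring B, the cyclobutane C2–C3–C8–C7, along C2–C3 and C7–C8, which unravels rings A and B to an acyclic (E)-dienyl amide. The key step, a crossed intramolecular [2+2] of a vinylketeniminium ion, closes both rings and sets C3, C7 and C8 in one operation. It exploits the bicyclo[3.1.1]heptene core, whose one-carbon bridges are a CH (C2, the former iminium carbon) and the methylated quaternary C8 (the former alkene terminus). The precursor is the (E)-10-silyloxy-7-methyl-3-methylidenedec-6-enoyl amide of (2R,5R)-2,5-dimethylpyrrolidine. Ring C is then closed onto the non-enolisable cyclobutanone by an ester aldol.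

Key step: step 7

Assumption: the sense of induction of the (2R,5R) amine in this crossed mode is taken from the model in step 7; if it proved opposite, the equally available (2S,5S) amine would replace it in step 6 with no other change.

Atom labels: C1 (quaternary, CH3 and CH2O-angelate), C2 (ring B CH), C3 (bridgehead next to the ketone), C4 (C=O), C5 (=CH), C6 (=C–CH3), C7 (allylic bridgehead), C8 (methylated quaternary carbon), C9 and C10 (CH2), C11 (CH–O-angelate). Ring A: C2, C3, C4, C5, C6, C7. Ring B: C2, C3, C8, C7. Ring C: C1, C2, C3, C8, C9, C10, C11. In these labels the target is 1S, 2S, 3R, 7R, 8R, 11R.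

Step 1
Reactants: 1 pent-4-yn-1-ol
Product: 2 tert-butyl(pent-4-yn-1-yloxy)diphenylsilane
Conditions: TBDPSCl, imidazole, CH2Cl2, 0 °C to rt
Reagents that add atoms: tert-butyl(chloro)diphenylsilane, CC(C)(C)[Si](Cl)(c1ccccc1)c1ccccc1
Why: Silyl ether formation on a primary alcohol; the bulky, acid-stable diphenylsilyl group is chosen because this oxygen later sits four atoms from a cationic carbon and must neither leave nor act as an internal nucleophile.

Step 2
Reactants: 2
Product: 5 (E)-6-[(tert-butyldiphenylsilyl)oxy]-3-methylhex-2-en-1-ol, via alkenylalane 3 (not isolated), via lithium alkenylaluminate 4 (not isolated)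
Conditions: Me3Al, Cp2ZrCl2 (25 mol %), CH2Cl2, 0 °C to rt; n-BuLi, THF, −30 °C; (CH2O)n, rt; aqueous work-up
Reagents that add atoms: trimethylaluminium, C[Al](C)C; formaldehyde (from paraformaldehyde), C=O
Why: Negishi carboalumination adds CH3 and Al syn across the terminal alkyne with Al on the terminal carbon, and hydroxymethylation of the aluminate goes with retention, so the (E)-trisubstituted alkene is fixed here.

Step 3
Reactants: 5
Product: 6 {[(E)-6-bromo-4-methylhex-4-en-1-yl]oxy}(tert-butyl)diphenylsilane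
Conditions: CBr4, PPh3, CH2Cl2, 0 °C
Reagents that add atoms: carbon tetrabromide, BrC(Br)(Br)Br
Why: Appel bromination of the primary allylic alcohol is an SN2 displacement under neutral conditions and should leave the alkene geometry and the silyl ether untouched.

Step 4
Reactants: 6; 7 3-methylbut-3-en-1-ol
Product: 9 (E)-10-[(tert-butyldiphenylsilyl)oxy]-7-methyl-3-methylidenedec-6-en-1-ol, via dilithio dianion 8 (not isolated)
Conditions: 7 (2.2 equiv), n-BuLi (4.2 equiv), TMEDA, Et2O, 0 °C to rt; then 6, THF, −78 to 0 °C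
Reagents that add atoms: none
Why: Dianion alkylation: the allylic C,O-dianion of isoprenol has two equivalent allylic termini and should attack the primary allylic bromide at its CH2 (SN2), installing the 1,1-disubstituted alkene and the two-carbon alcohol arm in one C–C bond formation.

Step 5
Reactants: 9
Product: 11 (E)-10-[(tert-butyldiphenylsilyl)oxy]-7-methyl-3-methylidenedec-6-enoic acid, via aldehyde 10 (not isolated)
Conditions: TEMPO (20 mol %), PhI(OAc)2 (2.2 equiv), MeCN–H2O (1:1), rt
Reagents that add atoms: water, O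
Why: Oxoammonium-mediated oxidation takes the primary alcohol through the aldehyde hydrate to the acid without strong acid or base, which should keep the 3-methylidene group out of conjugation.

Step 6
Reactants: 11; 12 (2R,5R)-2,5-dimethylpyrrolidine
Product: 14 (E)-10-[(tert-butyldiphenylsilyl)oxy]-1-[(2R,5R)-2,5-dimethylpyrrolidin-1-yl]-7-methyl-3-methylidenedec-6-en-1-one, via acid chloride 13 (not isolated)
Conditions: 1-chloro-N,N,2-trimethylprop-1-en-1-amine, CH2Cl2, 0 °C; then 12, pyridine, −20 to 0 °C
Reagents that add atoms: none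
Why: Amide formation by acylation of the hindered secondary amine with an acid chloride made under neutral conditions; should any vinylketene form, amine capture and α-protonation lead to the same β,γ-unsaturated amide.

Step 7
Reactants: 14
Product: 17 (1R,5S,7S)-7-{3-[(tert-butyldiphenylsilyl)oxy]propyl}-7-methyl-2-methylidenebicyclo[3.1.1]heptan-6-one, via vinylketeniminium triflate 15 (not isolated), via cyclobutaniminium triflate 16 (not isolated)
Conditions: Tf2O (1.2 equiv), 2,6-di-tert-butyl-4-methylpyridine (1.5 equiv), CH2Cl2, −30 °C to rt, 40 °C if needed; then aq. NaHCO3, 40 °C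
Reagents that add atoms: water, O
Why: Proposed new method: O-triflation of the amide and loss of the doubly activated α-proton should give vinylketeniminium ion 15, whose electrophilic central carbon (C2) is attacked by the alkene CH (C3), placing charge on the tertiary carbon C8, which the enamine carbon C7 then captures before hydrolysis of iminium 16 releases the ketone. The closest known reactions are the intramolecular keteniminium–alkene [2+2] of 2,5-dimethylpyrrolidine amides and the crossed [2+2] of vinylketenes from geranic-type acid chlorides, which gives this same bicyclo[3.1.1]heptan-6-one skeleton. Ring A (C2, C3, C4, C5, C6, C7) closes by six-membered exo attack of C3 on C2, and ring B (C2, C3, C8, C7) by four-membered closure of C7 onto C8 across it. C3 and C7 are tied cis by the one-carbon bridge, C8 follows from suprafacial addition to the (E)-alkene (methyl over ring A, silyloxypropyl chain on the far face), and the absolute sense comes from the C2-symmetric pyrrolidine, whose methyl on the carbon syn to the new C2–C3 bond in an enamine-like transition state should turn the disubstituted terminus C8 to one side. The step needs crossed rather than fused regiochemistry, secured by the trisubstituted alkene that stabilises charge at C8 and by the three-atom tether, and it needs a silent chain oxygen, secured by the bulky diphenylsilyl ether.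

Step 8
Reactants: 17
Product: 18 (1R,5S,7S)-7-(3-hydroxypropyl)-7-methyl-2-methylidenebicyclo[3.1.1]heptan-6-one
Conditions: Bu4NF, AcOH, THF, 0 °C to rt
Reagents that add atoms: none
Why: Fluoride desilylation buffered with acetic acid should spare the non-enolisable cyclobutanone and the exocyclic alkene; any bridged hemiketal with the ketone stays in equilibrium with the open alcohol.

Step 9
Reactants: 18
Product: 19 3-[(1R,5S,7S)-7-methyl-2-methylidene-6-oxobicyclo[3.1.1]heptan-7-yl]propanal
Conditions: Dess–Martin periodinane, NaHCO3, CH2Cl2, rt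
Reagents that add atoms: none
Why: Dess–Martin oxidation of the primary alcohol stops at the aldehyde under buffered conditions and draws the open hydroxy ketone out of any hemiketal equilibrium.

Step 10
Reactants: 19; 20 (S)-4-benzyl-3-propanoyl-1,3-oxazolidin-2-one
Product: 22 (4S)-4-benzyl-3-{(2S,3R)-3-hydroxy-2-methyl-5-[(1R,5S,7S)-7-methyl-2-methylidene-6-oxobicyclo[3.1.1]heptan-7-yl]pentanoyl}-1,3-oxazolidin-2-one, via boron enolate 21 (not isolated)
Conditions: 20, Bu2BOTf, i-Pr2NEt, CH2Cl2, 0 °C; then 19, −78 to 0 °C; MeOH–pH 7 buffer work-up without peroxide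
Reagents that add atoms: none
Why: Evans syn aldol: the (Z)-boron enolate reacts through a chair transition state on the face left open by the benzyl group, which sets C11 (3R) under reagent control at the aldehyde and not at the hindered ketone; peroxide is left out of the work-up to spare the cyclobutanone from ring expansion.

Step 11
Reactants: 22
Product: 23 methyl (2S,3R)-3-hydroxy-2-methyl-5-[(1R,5S,7S)-7-methyl-2-methylidene-6-oxobicyclo[3.1.1]heptan-7-yl]pentanoate
Conditions: MeMgBr, MeOH, CH2Cl2, 0 °C (MeOMgBr formed before 22 is added)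
Reagents that add atoms: methanol, CO
Why: Imide methanolysis (magnesium methoxide transesterification of the N-acyl oxazolidinone) frees the auxiliary under mild conditions with little retro-aldol cleavage; the configuration at C1 does not matter because that centre is enolised in step 13.

Step 12
Reactants: 23
Product: 24 methyl (2S,3R)-3-[(tert-butyldimethylsilyl)oxy]-2-methyl-5-[(1R,5S,7S)-7-methyl-2-methylidene-6-oxobicyclo[3.1.1]heptan-7-yl]pentanoate
Conditions: TBSCl, imidazole, DMF, rt
Reagents that add atoms: tert-butyl(chloro)dimethylsilane, CC(C)(C)[Si](C)(C)Cl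
Why: Silylation with the chloride–imidazole system is selective for the secondary alcohol over any tertiary hemiketal hydroxyl, and the bulky non-chelating silyl ether is the element that later steers the ring closure.

Step 13
Reactants: 24
Product: 27 tricyclic S-methyl xanthate (C1: CH3 and CO2CH3; C2: OC(=S)SCH3; C6=CH2; C11: OTBS), via lithium aldolate 25 (not isolated), via lithium xanthate 26 (not isolated)
Conditions: lithium 2,2,6,6-tetramethylpiperidide, THF, −78 to −40 °C; then CS2, DMPU, −78 to 0 °C; then MeI, rt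
Reagents that add atoms: carbon disulfide, S=C=S; iodomethane, CI
Why: Intramolecular aldol addition: the hydride-free base removes the only acidic proton (H-1; the ketone has none and cannot be reduced by this base), and the ester enolate adds to the strained C2 carbonyl through a chair-like closure in which H-11 eclipses the enolate (allylic strain) and the silyloxy group lies anti to the forming bond, which should set C1 with its methyl cis and its ester trans to O-11, while immediate conversion of the alkoxide into the xanthate forestalls retro-aldol opening.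

Step 14
Reactants: 27
Product: 28 tricyclic ester (C1: CH3 and CO2CH3; C2–H; C6=CH2; C11: OTBS; all six stereocentres as in the target)
Conditions: Bu3SnH, AIBN (cat.), toluene, 90 °C
Reagents that add atoms: none
Why: Barton–McCombie deoxygenation: the tertiary cyclobutyl radical at C2 has no β-hydrogen available for elimination and should take hydrogen on the only open face, that over ring A, because ring C holds C1 on the other.

Step 15
Reactants: 28
Product: 29 tricyclic ester with the endocyclic C5=C6 alkene (CH3 on C6)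
Conditions: RhCl3·3H2O (10 mol %), EtOH, 70 °C
Reagents that add atoms: none
Why: Rhodium-hydride-catalysed alkene isomerisation should move the exocyclic double bond to the favoured trisubstituted ring position, as in the change of β-pinene into α-pinene, without acid strong enough to open the cyclobutane.

Step 16
Reactants: 29
Product: 30 enone ester (C4=O, C5=C6; C1: CO2CH3; C11: OTBS)
Conditions: CrO3, 3,5-dimethylpyrazole, CH2Cl2, −20 °C
Reagents that add atoms: chromium trioxide, O=[Cr](=O)=O
Why: Allylic oxidation with the CrO3–3,5-dimethylpyrazole complex should convert the ring allylic CH2 (C4) into the enone, the position oxidised when α-pinene is turned into verbenone, while the bridgehead C7–H is protected by strain and the ester and silyl ether are inert.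

Step 17
Reactants: 30
Product: 31 diol (C1: CH2OH; C4: allylic OH, expected syn to the C8 bridge; C11: OTBS)
Conditions: i-Bu2AlH (5 equiv), CH2Cl2, −78 to 0 °C; aq. potassium sodium tartrate
Reagents that add atoms: none
Why: Hydride reduction takes the neopentyl ester to the primary alcohol and the enone by 1,2-addition to the allylic alcohol, hydride arriving anti to the C8 methyl; the C4 carbinol centre is removed in the next step.

Step 18
Reactants: 31
Product: 32 hydroxy enone (C1: CH2OH; C4=O; C11: OTBS)
Conditions: MnO2 (activated, excess), CH2Cl2, rt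
Reagents that add atoms: none
Why: MnO2 oxidation is selective for the allylic alcohol, which returns the enone and leaves the saturated neopentyl primary alcohol untouched.

Step 19
Reactants: 32
Product: 33 (1R,2R,5R,6S,7S,8R)-5-hydroxy-6-(hydroxymethyl)-2,6,11-trimethyltricyclo[5.4.0.0^2,8]undec-10-en-9-one
Conditions: HF·pyridine, pyridine, THF, 0 °C to rt
Reagents that add atoms: none
Why: Fluoride desilylation of the hindered secondary silyl ether under buffered conditions that the enone and the cyclobutane should tolerate.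

Step 20
Reactants: 33; 34 angelic acid
Product: 36 CNP0240716.2, via mixed anhydride 35 (not isolated)
Conditions: 34 (6 equiv), 2,4,6-trichlorobenzoyl chloride, Et3N, toluene, rt; then 33, 80 °C
Reagents that add atoms: none
Why: Yamaguchi-type esterification through the angelic 2,4,6-trichlorobenzoic mixed anhydride, run without a nucleophilic catalyst, is the variant known to acylate hindered alcohols while keeping the (Z)-geometry of angelates.

Compound list
1 | pent-4-yn-1-ol | C#CCCCO | starting material
2 | tert-butyl(pent-4-yn-1-yloxy)diphenylsilane | C#CCCCO[Si](c1ccccc1)(c1ccccc1)C(C)(C)C | intermediate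
3 | dimethyl{(E)-5-[(tert-butyldiphenylsilyl)oxy]-2-methylpent-1-en-1-yl}alane | C[Al](C)/C=C(\C)CCCO[Si](c1ccccc1)(c1ccccc1)C(C)(C)C | intermediate
4 | lithium butyl{(E)-5-[(tert-butyldiphenylsilyl)oxy]-2-methylpent-1-en-1-yl}dimethylaluminate | [Li+].CCCC[Al-](C)(C)/C=C(\C)CCCO[Si](c1ccccc1)(c1ccccc1)C(C)(C)C | intermediate
5 | (E)-6-[(tert-butyldiphenylsilyl)oxy]-3-methylhex-2-en-1-ol | OC/C=C(\C)CCCO[Si](c1ccccc1)(c1ccccc1)C(C)(C)C | intermediate
6 | {[(E)-6-bromo-4-methylhex-4-en-1-yl]oxy}(tert-butyl)diphenylsilane | BrC/C=C(\C)CCCO[Si](c1ccccc1)(c1ccccc1)C(C)(C)C | intermediate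
7 | 3-methylbut-3-en-1-ol | C=C(C)CCO | starting material
8 | dilithio dianion of 7 (lithium 3-(lithiomethyl)but-3-en-1-olate) | [Li]CC(=C)CCO[Li] | intermediate
9 | (E)-10-[(tert-butyldiphenylsilyl)oxy]-7-methyl-3-methylidenedec-6-en-1-ol | OCCC(=C)CC/C=C(\C)CCCO[Si](c1ccccc1)(c1ccccc1)C(C)(C)C | intermediate
10 | (E)-10-[(tert-butyldiphenylsilyl)oxy]-7-methyl-3-methylidenedec-6-enal | O=CCC(=C)CC/C=C(\C)CCCO[Si](c1ccccc1)(c1ccccc1)C(C)(C)C | intermediate
11 | (E)-10-[(tert-butyldiphenylsilyl)oxy]-7-methyl-3-methylidenedec-6-enoic acid | OC(=O)CC(=C)CC/C=C(\C)CCCO[Si](c1ccccc1)(c1ccccc1)C(C)(C)C | intermediate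
12 | (2R,5R)-2,5-dimethylpyrrolidine | C[C@@H]1CC[C@@H](C)N1 | starting material
13 | (E)-10-[(tert-butyldiphenylsilyl)oxy]-7-methyl-3-methylidenedec-6-enoyl chloride | ClC(=O)CC(=C)CC/C=C(\C)CCCO[Si](c1ccccc1)(c1ccccc1)C(C)(C)C | intermediate
14 | (E)-10-[(tert-butyldiphenylsilyl)oxy]-1-[(2R,5R)-2,5-dimethylpyrrolidin-1-yl]-7-methyl-3-methylidenedec-6-en-1-one | C[C@@H]1CC[C@@H](C)N1C(=O)CC(=C)CC/C=C(\C)CCCO[Si](c1ccccc1)(c1ccccc1)C(C)(C)C | intermediate
15 | (2R,5R)-1-{(E)-10-[(tert-butyldiphenylsilyl)oxy]-7-methyl-3-methylidenedeca-1,6-dien-1-ylidene}-2,5-dimethylpyrrolidin-1-ium triflate | C[C@@H]1CC[C@@H](C)[N+]1=C=CC(=C)CC/C=C(\C)CCCO[Si](c1ccccc1)(c1ccccc1)C(C)(C)C.[O-]S(=O)(=O)C(F)(F)F | intermediate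
16 | (2R,5R)-1-[(1R,5S,7S)-7-{3-[(tert-butyldiphenylsilyl)oxy]propyl}-7-methyl-2-methylidenebicyclo[3.1.1]heptan-6-ylidene]-2,5-dimethylpyrrolidin-1-ium triflate | C[C@@H]1CC[C@@H](C)[N+]1=C1[C@H]2CCC(=C)[C@@H]1[C@@]2(C)CCCO[Si](c1ccccc1)(c1ccccc1)C(C)(C)C.[O-]S(=O)(=O)C(F)(F)F | intermediate
17 | (1R,5S,7S)-7-{3-[(tert-butyldiphenylsilyl)oxy]propyl}-7-methyl-2-methylidenebicyclo[3.1.1]heptan-6-one | O=C1[C@H]2CCC(=C)[C@@H]1[C@@]2(C)CCCO[Si](c1ccccc1)(c1ccccc1)C(C)(C)C | intermediate
18 | (1R,5S,7S)-7-(3-hydroxypropyl)-7-methyl-2-methylidenebicyclo[3.1.1]heptan-6-one | O=C1[C@H]2CCC(=C)[C@@H]1[C@@]2(C)CCCO | intermediate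
19 | 3-[(1R,5S,7S)-7-methyl-2-methylidene-6-oxobicyclo[3.1.1]heptan-7-yl]propanal | O=C1[C@H]2CCC(=C)[C@@H]1[C@@]2(C)CCC=O | intermediate
20 | (S)-4-benzyl-3-propanoyl-1,3-oxazolidin-2-one | CCC(=O)N1[C@@H](Cc2ccccc2)COC1=O | starting material
21 | (Z)-dibutylboron enolate of 20 | C/C=C(\OB(CCCC)CCCC)N1[C@@H](Cc2ccccc2)COC1=O | intermediate
22 | (4S)-4-benzyl-3-{(2S,3R)-3-hydroxy-2-methyl-5-[(1R,5S,7S)-7-methyl-2-methylidene-6-oxobicyclo[3.1.1]heptan-7-yl]pentanoyl}-1,3-oxazolidin-2-one | O=C1[C@H]2CCC(=C)[C@@H]1[C@@]2(C)CC[C@@H](O)[C@H](C)C(=O)N1[C@@H](Cc2ccccc2)COC1=O | intermediate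
23 | methyl (2S,3R)-3-hydroxy-2-methyl-5-[(1R,5S,7S)-7-methyl-2-methylidene-6-oxobicyclo[3.1.1]heptan-7-yl]pentanoate | O=C1[C@H]2CCC(=C)[C@@H]1[C@@]2(C)CC[C@@H](O)[C@H](C)C(=O)OC | intermediate
24 | methyl (2S,3R)-3-[(tert-butyldimethylsilyl)oxy]-2-methyl-5-[(1R,5S,7S)-7-methyl-2-methylidene-6-oxobicyclo[3.1.1]heptan-7-yl]pentanoate | O=C1[C@H]2CCC(=C)[C@@H]1[C@@]2(C)CC[C@@H](O[Si](C)(C)C(C)(C)C)[C@H](C)C(=O)OC | intermediate
25 | lithium aldolate of the closed tricycle (C1: CH3, CO2CH3; C2: OLi; C6=CH2; C11: OTBS) | COC(=O)[C@]1(C)[C@]2(O[Li])[C@H]3CCC(=C)[C@@H]2[C@@]3(C)CC[C@H]1O[Si](C)(C)C(C)(C)C | intermediate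
26 | lithium xanthate of the tricycle (C2: OC(=S)SLi) | COC(=O)[C@]1(C)[C@]2(OC(=S)S[Li])[C@H]3CCC(=C)[C@@H]2[C@@]3(C)CC[C@H]1O[Si](C)(C)C(C)(C)C | intermediate
27 | tricyclic S-methyl xanthate (C1: CH3, CO2CH3; C2: OC(=S)SCH3; C6=CH2; C11: OTBS) | COC(=O)[C@]1(C)[C@]2(OC(=S)SC)[C@H]3CCC(=C)[C@@H]2[C@@]3(C)CC[C@H]1O[Si](C)(C)C(C)(C)C | intermediate
28 | tricyclic ester (C1: CH3, CO2CH3; C2–H; C6=CH2; C11: OTBS) | COC(=O)[C@]1(C)[C@@H]2[C@H]3CCC(=C)[C@@H]2[C@@]3(C)CC[C@H]1O[Si](C)(C)C(C)(C)C | intermediate
29 | tricyclic ester with endocyclic C5=C6 (CH3 on C6) | COC(=O)[C@]1(C)[C@@H]2[C@H]3CC=C(C)[C@@H]2[C@@]3(C)CC[C@H]1O[Si](C)(C)C(C)(C)C | intermediate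
30 | enone ester (C4=O; C1: CO2CH3; C11: OTBS) | COC(=O)[C@]1(C)[C@@H]2[C@H]3C(=O)C=C(C)[C@@H]2[C@@]3(C)CC[C@H]1O[Si](C)(C)C(C)(C)C | intermediate
31 | diol (C1: CH2OH; C4: OH, configuration as expected from hydride attack anti to the C8 methyl; C11: OTBS) | OC[C@]1(C)[C@@H]2[C@H]3[C@H](O)C=C(C)[C@@H]2[C@@]3(C)CC[C@H]1O[Si](C)(C)C(C)(C)C | intermediate
32 | hydroxy enone (C1: CH2OH; C4=O; C11: OTBS) | OC[C@]1(C)[C@@H]2[C@H]3C(=O)C=C(C)[C@@H]2[C@@]3(C)CC[C@H]1O[Si](C)(C)C(C)(C)C | intermediate
33 | (1R,2R,5R,6S,7S,8R)-5-hydroxy-6-(hydroxymethyl)-2,6,11-trimethyltricyclo[5.4.0.0^2,8]undec-10-en-9-one | OC[C@]1(C)[C@@H]2[C@H]3C(=O)C=C(C)[C@@H]2[C@@]3(C)CC[C@H]1O | intermediate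
34 | angelic acid, (Z)-2-methylbut-2-enoic acid | C/C=C(/C)C(=O)O | starting material
35 | (Z)-2-methylbut-2-enoic 2,4,6-trichlorobenzoic anhydride | C/C=C(/C)C(=O)OC(=O)c1c(Cl)cc(Cl)cc1Cl | intermediate
36 | CNP0240716.2, the bis-angelate of 33 (angelate on the C1 CH2O and on O-11) | C/C=C(/C)C(=O)OC[C@]1(C)[C@@H]2[C@H]3C(=O)C=C(C)[C@@H]2[C@@]3(C)CC[C@H]1OC(=O)/C(C)=C\C | target

Total step count: 20. Longest linear sequence: 20 steps, from pent-4-yn-1-ol (1) to 36.

Steps most likely to fail

1. Step 7 (proposed new method). The cationic intermediate may lose a proton or close in the fused sense in place of the crossed one, and the remote auxiliary may discriminate poorly between the two faces. The fallback uses the known crossed [2+2] of vinylketenes and sets out from acid 11. Acid 11 is converted into acid chloride 13 as in step 6, and slow addition of 13 to Et3N in refluxing toluene at high dilution should generate the vinylketene F1, which cyclises to the racemic ketone, that is 17 together with its mirror-image ketone F2. The mixture is carried through steps 8 and 9, giving 18 and 19 beside the mirror-image alcohol F3 and the mirror-image aldehyde F4. The aldol of step 10 then turns the enantiomers into the diastereomers 22 and the diastereomeric aldol F5, which are separated by chromatography (preparative HPLC if needed). The route is rejoined at 22.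

2. Step 13. Thiocarbonylation of the hindered tertiary lithium alkoxide may be slow, so that on warming the aldolate reopens by retro-aldol cleavage or the enolate expels silanolate. The fallback separates ring closure from activation and sets out from 24. Cyclisation with lithium 2,2,6,6-tetramethylpiperidide and protonation with AcOH at −78 °C should give the tertiary cyclobutanol F6. Acylation with methyl chlorooxoacetate, DMAP and pyridine in CH2Cl2 gives the methyl oxalate F7. Reduction of this tertiary oxalate with Bu3SnH and AIBN in refluxing toluene should give 28, where the route is rejoined.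

3. Step 20. Acylation of the hindered C11 hydroxyl may stall, and prolonged heating may isomerise the angelate to the tiglate. The fallback builds the (Z)-alkenes in place and sets out from diol 33. Esterification of both hydroxyls with 2-[bis(2,2,2-trifluoroethoxy)phosphoryl]propanoic acid (EDC, DMAP, CH2Cl2) gives the bis-phosphonate F8. A twofold Still–Gennari olefination with acetaldehyde (KN(SiMe3)2, 18-crown-6, THF, −78 °C) should then give 36 directly.

Further compounds
F1 | step 7 | (E)-10-[(tert-butyldiphenylsilyl)oxy]-7-methyl-3-methylidenedeca-1,6-dien-1-one (vinylketene) | O=C=CC(=C)CC/C=C(\C)CCCO[Si](c1ccccc1)(c1ccccc1)C(C)(C)C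
F2 | step 7 | (1S,5R,7R)-7-{3-[(tert-butyldiphenylsilyl)oxy]propyl}-7-methyl-2-methylidenebicyclo[3.1.1]heptan-6-one (mirror image of 17) | O=C1[C@@H]2CCC(=C)[C@H]1[C@]2(C)CCCO[Si](c1ccccc1)(c1ccccc1)C(C)(C)C
F3 | step 7 | (1S,5R,7R)-7-(3-hydroxypropyl)-7-methyl-2-methylidenebicyclo[3.1.1]heptan-6-one (mirror image of 18) | O=C1[C@@H]2CCC(=C)[C@H]1[C@]2(C)CCCO
F4 | step 7 | 3-[(1S,5R,7R)-7-methyl-2-methylidene-6-oxobicyclo[3.1.1]heptan-7-yl]propanal (mirror image of 19) | O=C1[C@@H]2CCC(=C)[C@H]1[C@]2(C)CCC=O
F5 | step 7 | (4S)-4-benzyl-3-{(2S,3R)-3-hydroxy-2-methyl-5-[(1S,5R,7R)-7-methyl-2-methylidene-6-oxobicyclo[3.1.1]heptan-7-yl]pentanoyl}-1,3-oxazolidin-2-one (diastereomer of 22) | O=C1[C@@H]2CCC(=C)[C@H]1[C@]2(C)CC[C@@H](O)[C@H](C)C(=O)N1[C@@H](Cc2ccccc2)COC1=O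
F6 | step 13 | tertiary cyclobutanol, the protonated form of 25 (C1: CH3, CO2CH3; C2: OH; C6=CH2; C11: OTBS) | COC(=O)[C@]1(C)[C@]2(O)[C@H]3CCC(=C)[C@@H]2[C@@]3(C)CC[C@H]1O[Si](C)(C)C(C)(C)C
F7 | step 13 | methyl oxalate of F6 (C2: OC(=O)CO2CH3) | COC(=O)[C@]1(C)[C@]2(OC(=O)C(=O)OC)[C@H]3CCC(=C)[C@@H]2[C@@]3(C)CC[C@H]1O[Si](C)(C)C(C)(C)C
F8 | step 20 | bis{2-[bis(2,2,2-trifluoroethoxy)phosphoryl]propanoate} of 33 (mixture of epimers at the two phosphonate-bearing carbons) | CC(C(=O)OC[C@]1(C)[C@@H]2[C@H]3C(=O)C=C(C)[C@@H]2[C@@]3(C)CC[C@H]1OC(=O)C(C)P(=O)(OCC(F)(F)F)OCC(F)(F)F)P(=O)(OCC(F)(F)F)OCC(F)(F)F
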